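Which flask ends with the most target at 80 min, and does ash, warmed late, keep what its cool hour gave it?

the same everywhere: substrate 0.94 M
- Wednesday's: capture agent 0.0094 M; temperature 20 °C; run made earlier
- Tuesday's: capture agent 0.038 M; temperature 35 °C; run made earlier
- alder: capture agent 0.0188 M; temperature 45 °C; time 80 min
- oak: capture agent 0.0188 M; temperature 25 °C; time 80 min
- ash: capture agent 0.0188 M; at 25 °C until 1.0 h, from then on at 45 °C; time 80 min

| run | time / min | target / % |
|---|---|---|
| Wednesday's | 50.0 | 51.4 |
| Wednesday's | 90.0 | 49.7 |
| Wednesday's | 180 | 47.3 |
| Wednesday's | 300 | 45.7 |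
| Tuesday's | 25.0 | 18.3 |
| Tuesday's | 50.0 | 20.8 |
| Tuesday's | 80.0 | 19.7 |
| Tuesday's | 90.0 | 19.0 |
| Tuesday's | 120 | 21.6 |

(standard deviation of a reading: 1 percentage point)

- which flask leads in amount of target, in percent of the substrate charged ("all alike" within 1.5 percentage points) (alder / oak / ash / all alike)
- how much target is there at the end, in percent of the substrate charged: alder
- how much target is there at the end, in percent of the substrate charged: oak
- how much target is there at the end, in percent of the substrate charged: ash

- a reading or a percentage of target counts all its forms, free or not

I began with the rate. In Wednesday's run target lost 1.7 percentage points in the first 40.0 min between readings but 1.6 points in the last 120 min, so the fall per minute slowed by a factor of 3.19, a reading with the scatter on it. I took that as a fall heading for a stop. Tuesday's hotter run showed no fall beyond its scatter from its first reading on, standing about 19.9%. So I put the crossing from speed to balance, kinetic to thermodynamic control, early at 35 °C and late at 20 °C. Capture agent differed too, but in Tuesday's run it was 4.04% of the substrate, less than the 26 points between the runs, so I laid the gap on temperature.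

Past the crossing, what counts is the ratio of target to the rest of the charge: 0.842 at 20 °C and 0.248 at 35 °C. I carried their quotient, the fall of the resting ratio across that gap of temperature, 3.39. Spread evenly over the degrees, it gave me a ratio of 0.110 at 45 °C, or 9.91% target, and 0.560 at 25 °C, or 35.9%. Ash's 20.0 min of heat were fewer than Tuesday's 25.0 min, but hotter, so I put ash on alder's level, with oak leading.

The forecast named oak, with 10% for alder, 37% for oak and 11.5% for ash, a little above my ash figure: “I therefore read temperature as the main driver”.

The flasks gave oak in the lead: alder 9.64%, oak 36.4%, ash 9.65%.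

    substrate → open intermediate (k = 4.70 min⁻¹, Ea = 87.0 kJ mol⁻¹)
    open intermediate ⇌ target (K = 1.90, k = 0.210 min⁻¹, Ea = 94.0 kJ mol⁻¹, ΔH = −53.0 kJ mol⁻¹)
    open intermediate ⇌ isomer of the product (K = 2.30, k = 0.0710 min⁻¹, Ea = 95.0 kJ mol⁻¹, ΔH = 17.0 kJ mol⁻¹)
    open intermediate + capture agent → trapped intermediate (k = 0.110 L mol⁻¹ min⁻¹, Ea = 69.0 kJ mol⁻¹)
    substrate + target ⇌ idle adduct, settled at all times (K = 0.330 L mol⁻¹, ΔH = −1.00 kJ mol⁻¹)
    (constants at 25 °C)

The fall of 3.39 had carried the ratio to 0.110 for alder, where the flask stands at 0.107, and to 0.560 for oak, where it stands at 0.572. Alder ends so low because target returns to open intermediate. With that return taken away, the same flask ends at 99.5% target instead of 9.64%.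

Readings and results are calculated with made-up constants; the scatter is artificial.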